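Slowness shows at the start of both earlier runs: up to 0.833 min the target stands within scatter of nothing, although the south-west and north-east charges differ.

all flasks: gas phase 200 mM (held)

| charge | substrate | remark | time |
|---|---|---|---|
| south-west | 1.4 M | run made earlier |  |
| north-east | 2.2 M | run made earlier |  |
| flask | 1.0 M |  | 5.0 min |

| run | time / min | target / % | substrate / % |
|---|---|---|---|
| south-west | 0.250 | 0.5 | 100.0 |
| south-west | 0.333 | 0.2 | 99.5 |
| south-west | 0.500 | 0.8 | 100.5 |
| south-west | 0.833 | 0.3 | 100.0 |
| south-west | 1.33 | 0.8 | 97.8 |
| south-west | 2.00 | 2.4 | 97.3 |
| south-west | 3.00 | 3.5 | 94.9 |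
| north-east | 0.250 | 0 | 100.1 |
| north-east | 0.333 | 0.3 | 100.7 |
| north-east | 0.500 | 0.2 | 98.9 |
| north-east | 0.833 | 0.5 | 99.6 |
| north-east | 1.33 | 0.7 | 99.6 |
| north-east | 2.00 | 1.8 | 97.7 |
| north-east | 3.00 | 4.0 | 95.7 |

(scatter of a reading: 0.5 percentage points)

- the target standing at 5.0 min, as a percentage of the substrate charged
- concentration of dissolved gas in solution at 5.0 min, in percent of saturation

- the numbers in the tables scatter with a standard deviation of 0.5 percentage points
- at the start none of the gas phase is in solution

The ledger counts substrate, the limiting reagent while the gas is held. The two runs coincide in percent, so they pool, and each reacted share is booked twice, as target found and as substrate missing. The four numbers average 2.30 % reacted at 2.00 min and 4.23 % at 3.00 min. That late end is a line of slope 0.0193 min⁻¹, a pseudo-first-order constant read from the runs. Run back, it meets zero at 0.805 min: this is the lost time, the delay while the solution fills with gas.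

Taken over to the flask at 1.0 M, the line books 8.10 % as reacted by 5.0 min and leaves 91.9 % as substrate. At the other end, supply meets use when the shortfall from saturation equals use times lost time, 15.5 mM, so this reckoning puts the solution at 92.2 %.

The forecast, reckoned differently, gives 8.4 % (7.2 % to 10 %) and 96 % (84 % to 99.9 %), holding that “This fits a rate proportional to dissolved gas”.

The flask gives 7.63 % target and 86.9 % of saturation, with 92 % of its substrate left.

    substrate + dissolved gas → target (k = 0.120 M⁻¹ min⁻¹)
    gas phase ⇌ dissolved gas, rate k2*(csat - [dissolved gas]) (kL = 0.980 min⁻¹)
    dissolved gas ⇌ dormant form (K = 1.20, k = 0.0190 min⁻¹)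
    dissolved gas + target → over-reacted product (k = 0.220 M⁻¹ min⁻¹)

The largest single effect on this flask's target is the time of reading: left to 50.0 min, the flask holds 24.6 %, a gain of 17 percentage points, against 2.5 points gained when the crossing of gas into solution loses its slowness. Slope times lost time prices that delay at 1.6 points, a figure read from scattered readings. The neighbour flask read at 80 s lies past the lost time, where the line gives 1.02 % and that flask holds 1.32 % target.

The runs were computed with made-up constants, noise included.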